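The readings were computed with made-up constants.

The constants of this flask are hidden, so what you have is its own dawn run, and that run shows a plateau and the approach to it.

| flask | starting material | second substrate | free enzyme | temperature | remark | time |
|---|---|---|---|---|---|---|
| dawn | 0.050 M | 0.50 equiv | 0.033 mol% | 5 °C | the very flask that is asked about, followed so far |  |
| flask | 0.050 M | 0.500 equiv | 0.033 mol% | 5 °C |  | 8.0 d |

- dawn (time / d: target / %): 0.417: 13.4; 0.625: 17.7; 1.04: 24.7; 1.67: 30.2; 3.00: 33.7; 5.00: 33.7

(standard deviation of a reading: 0.3 percentage points)

- blue: change nothing and wait 4.0 d more
- red: at 8.0 d add second substrate, 50.0% of the amount charged, then wait 4.0 d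
- amber: at 8.0 d take out 90% of the first product then present, then wait 4.0 d
- green: at 8.0 d add free enzyme, 50.0% of the amount charged, then wait 4.0 d
- grey: at 8.0 d raise the temperature by 20 K, then wait 4.0 d

- percent here means starting material units held: one homo dimer B counts as two
- what is added takes up no volume worth counting
- the analysis behind the earlier runs scatters by 0.3 percentage points, standard deviation
- what may be going on: free enzyme -> unfolded enzyme; starting material + free enzyme <-> first complex; first complex <-> loaded enzyme + first product; second substrate + loaded enzyme <-> second complex; second complex -> free enzyme + target; 2 second substrate -> homo dimer A; 2 starting material -> homo dimer B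
- the earlier runs do not show what temperature does; that part of a forecast is a guess

- target, in percent of the starting material first charged, at 8.0 d
- what to do for the largest gain in target; "none" if nothing gains more than 2 percentage points (blue / red / amber / green / grey / none)
- target present, in percent of the starting material first charged, after amber
- target present, in percent of the starting material first charged, after grey

Target reads 33.7% at 3.00 d and 33.7% at 5.00 d, and between the first and fourth readings the gap to that plateau shrinks at 1.40 d⁻¹. I therefore reckon target at 8.0 d as the plateau, 33.7%.

Two end states give that number. In the first, the enzyme has died, with a half-life of 0.495 d, and second substrate is left over. In the second, second substrate, the limiting reagent at 0.50 equiv, has been consumed, part of it paired to homo dimer A, while the enzyme still works. Their agreement on the number checks nothing, since both lean on the same plateau. The exponential gap cheats as a witness too: capture first order in c(second substrate) on a steady catalyst also gives an exponential tail, once the pairing, second order in c(second substrate), has faded.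

They part on what a new dose does, so I set a rule for the second end state. In that end state the dawn dose of 0.50 equiv put, by the plateau reading, 67.4% of itself into target. Pairing is second order in c(second substrate) and capture first order, so with the enzyme and starting material charges of the dawn run held, I write the share of a dose reaching target as B over B plus the dose. That gives B = 103% of the starting material charged, the crossover dose, at which target and homo dimer A take equal shares. Red adds a dose of 25.0% of the starting material charged, so on a living enzyme I reckon it gives 20 percentage points. On a dead enzyme it gives nothing.

The forecast took the first end state: 33.8% now, 33.8% after amber, 33.8% after grey, and green as best, on the ground that “Only fresh enzyme restarts the reaction”.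

The flask gives 34.3% now, 34.3% after amber, 34.3% after grey, and red as best, with a gain of 20 points, against 0 points for green.

    free enzyme → unfolded enzyme (k = 3.86 × 10⁻⁷ s⁻¹, Ea = 216 kJ mol⁻¹)
    starting material + free enzyme ⇌ first complex (K = 52.0 L mol⁻¹, k = 12.5 L mol⁻¹ s⁻¹, Ea = 51.0 kJ mol⁻¹, ΔH = −8.00 kJ mol⁻¹)
    first complex ⇌ loaded enzyme + first product (K = 0.0650 M, k = 0.0384 s⁻¹, Ea = 67.0 kJ mol⁻¹, ΔH = −64.0 kJ mol⁻¹)
    second substrate + loaded enzyme ⇌ second complex (K = 19.0 L mol⁻¹, k = 17.5 L mol⁻¹ s⁻¹, Ea = 52.0 kJ mol⁻¹, ΔH = −24.0 kJ mol⁻¹)
    second complex → free enzyme + target (k = 0.0864 s⁻¹, Ea = 77.0 kJ mol⁻¹)
    2 second substrate → homo dimer A (k = 2.32 × 10⁻⁴ L mol⁻¹ s⁻¹, Ea = 65.0 kJ mol⁻¹)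
    2 starting material → homo dimer B (k = 4.13 × 10⁻⁸ L mol⁻¹ s⁻¹, Ea = 87.0 kJ mol⁻¹)
    (constants at 5 °C)

At 8.00 d the flask holds 0% of its second substrate, while 97.0% of the catalyst can still turn over. The crossover dose B gave 20 points for red, and red gained 20 points. Applied to the neighbour flask charged with 2.00 equiv, B gives 68.0%, more than the 56.4% of target that flask holds at 8.00 d.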